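**Plan**
- Retrosynthesis: cut the enol ester O–acyl bond (isovaleryl chloride), take the C2' ketone back to CH2 and the C1' ketone back to a silyl-protected carbinol, then open ring B at the O1–C2 lactone bond with C3–C4 saturated.
- Ring A is then cut at C8–C8a, C6–C7 and C4a–C8a. In coumarin numbering it carries O1 on C8a, the side-chain carbon on C8 and OMe on C7 as three neighbours, H on C6 and C5, and the propanoate chain on C4a; a vinylketene (C8a, C6, C5, C4a) and an ynol ether (C8, C7) deliver exactly this pattern.
- Forward: Wittig olefination and diazo transfer give the diazoketone; methoxyacetylide addition and silylation give the ynol ether; benzannulation builds ring A; lactonization and dehydrogenation build ring B; the side chain is then oxidised twice and O-acylated.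
- Stereochemistry: the target has no stereocentre and no stereogenic alkene; the enone is E from the stabilised ylide, and the carbinol carbon is carried racemic and erased in step 9.

Key step: step 5

Remark: because the target is achiral, every intermediate that carries the silyloxy- or hydroxy-bearing side-chain carbon is used as a racemate.

**Route**

Step 1
Reactants: 1 methyl 4-oxobutanoate
Product: 2 methyl (E)-6-oxohept-4-enoate
Conditions: Ph3P=CHCOCH3 (1.1 equiv), CH2Cl2, 40 °C
Reagents that add atoms: 1-(triphenylphosphoranylidene)propan-2-one, CC(=O)C=P(c1ccccc1)(c1ccccc1)c1ccccc1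
Why: Wittig olefination with the ketone-stabilised ylide should give the (E)-enone selectively because the oxaphosphetane forms reversibly and collapses through the trans arrangement, and the methyl ester does not react with this ylide.

Step 2
Reactants: 2 methyl (E)-6-oxohept-4-enoate
Product: 4 methyl (E)-7-diazo-6-oxohept-4-enoate, via trifluoroacetyl diketone 3 (not isolated)
Conditions: LiN(SiMe3)2 (1.1 equiv), THF, −78 °C; CF3CO2CH2CF3; aq. HCl work-up, crude 3 used at once; 4-acetamidobenzenesulfonyl azide (p-ABSA), Et3N, H2O (1 equiv), MeCN, 25 °C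
Reagents that add atoms: 4-acetamidobenzenesulfonyl azide, CC(=O)Nc1ccc(cc1)S(=O)(=O)N=[N+]=[N-] (supplies the N2 unit); 2,2,2-trifluoroethyl trifluoroacetate, FC(F)(F)COC(=O)C(F)(F)F (its trifluoroacetyl group is carried only by 3)
Why: Detrifluoroacetylative diazo transfer, in which kinetic deprotonation of the methyl ketone (more acidic than the ester α-CH2) and Claisen-type trifluoroacetylation give 3, whose activated methylene takes the diazo group from the sulfonyl azide while the trifluoroacetyl group leaves on the sulfonamide nitrogen.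

Step 3
Reactants: 5 2-chloro-1,1-dimethoxyethane (chloroacetaldehyde dimethyl acetal); 6 3-methylbutanal (isovaleraldehyde)
Product: 8 rac-1-methoxy-5-methylhex-1-yn-3-ol, via methoxyethynyllithium 7 (not isolated)
Conditions: Et2NH, n-BuLi (3 equiv each), THF, −78 to 0 °C; then 6, −78 °C; H2O quench, basic work-up
Reagents that add atoms: none
Why: Three equivalents of LiNEt2 remove MeOH and then HCl from the chloroacetal and deprotonate the resulting methoxyacetylene to acetylide 7, whose 1,2-addition to the aldehyde gives the racemic propargylic alcohol, with the work-up kept basic to prevent Meyer–Schuster rearrangement.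

Step 4
Reactants: 8 rac-1-methoxy-5-methylhex-1-yn-3-ol
Product: 9 rac-tert-butyl[(1-methoxy-5-methylhex-1-yn-3-yl)oxy]dimethylsilane
Conditions: TBSCl, imidazole, DMF, 0 to 25 °C
Reagents that add atoms: tert-butyldimethylsilyl chloride, CC(C)(C)[Si](C)(C)Cl
Why: Imidazole-promoted silylation of a secondary alcohol runs under basic conditions that spare the acid-labile ynol ether, and the silyl ether keeps the hydroxyl from adding to the ketene in step 5.

Step 5
Reactants: 4 methyl (E)-7-diazo-6-oxohept-4-enoate; 9 rac-tert-butyl[(1-methoxy-5-methylhex-1-yn-3-yl)oxy]dimethylsilane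
Product: 14 rac-methyl 3-{3-[1-(tert-butyldimethylsilyloxy)-3-methylbutyl]-2-hydroxy-4-methoxyphenyl}propanoate, via vinylketene 10 (not isolated), via 4-vinylcyclobutenone 11 (not isolated), via dienylketene 12 (not isolated), via cyclohexadienone 13 (not isolated)
Conditions: 9 (1.5 equiv), degassed ClCH2CH2Cl, hν (254 nm, Vycor), 25 °C; then 80 °C
Reagents that add atoms: none
Why: Light expels N2 from 4 and the photochemical Wolff rearrangement gives vinylketene 10, whose carbonyl carbon is attacked by the nucleophilic β-carbon of ynol ether 9 in a regiospecific [2+2] cycloaddition that forms C8–C8a and C6–C7 in cyclobutenone 11. Four-electron conrotatory ring opening of 11 (thermal or photochemical) gives dienylketene 12, and ring A closes by thermal six-electron disrotatory electrocyclization that forms C4a–C8a, after which dienone 13 tautomerises to the phenol. The closest known reaction type is the Danheiser benzannulation in its diazoketone variant with alkoxyalkynes, which gives resorcinol monoethers of this substitution pattern. No lasting stereocentre is made, since the sp3 ring carbon of 11 and 13 becomes aromatic and the silyloxy carbon stays racemic. The one selectivity needed is the regiochemistry of the ketene–alkyne union, and it is secured by the oxygen-polarised triple bond, which places the ketene oxygen (future O1), the silyloxyalkyl carbon (C8) and the methoxy carbon (C7) on three adjacent ring atoms. The alkyne is used in excess so that 10 is trapped before it dimerises or acylates the product phenol, a methoxy ynol ether has no β-hydrogen for retro-ene loss at 80 °C, and the neutral medium spares the silyl ether and the methyl ester.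

Step 6
Reactants: 14 rac-methyl 3-{3-[1-(tert-butyldimethylsilyloxy)-3-methylbutyl]-2-hydroxy-4-methoxyphenyl}propanoate
Product: 15 rac-8-[1-(tert-butyldimethylsilyloxy)-3-methylbutyl]-7-methoxy-3,4-dihydro-2H-chromen-2-one
Conditions: PPTS (0.1 equiv), PhMe, 110 °C, 5 Å molecular sieves
Reagents that add atoms: none
Why: Acid-catalysed lactonization of the ortho-hydroxy dihydrocinnamate closes the six-membered ring B as the sieves take up methanol, and a weak pyridinium acid in an aprotic solvent should not ionise the hindered benzylic silyl ether.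

Step 7
Reactants: 15 rac-8-[1-(tert-butyldimethylsilyloxy)-3-methylbutyl]-7-methoxy-3,4-dihydro-2H-chromen-2-one
Product: 16 rac-8-[1-(tert-butyldimethylsilyloxy)-3-methylbutyl]-7-methoxy-2H-chromen-2-one
Conditions: DDQ (2 equiv), 1,4-dioxane, 100 °C
Reagents that add atoms: none
Why: DDQ dehydrogenation of a dihydrocoumarin proceeds by hydride abstraction from C4, whose cation is stabilised by the para methoxy group on C7, followed by loss of the C3 proton, while the other benzylic C–H lies between two ortho substituents and is held near the ring plane, out of overlap with the arene.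

Step 8
Reactants: 16 rac-8-[1-(tert-butyldimethylsilyloxy)-3-methylbutyl]-7-methoxy-2H-chromen-2-one
Product: 17 rac-8-(1-hydroxy-3-methylbutyl)-7-methoxy-2H-chromen-2-one
Conditions: Bu4NF, AcOH (1.5 equiv each), THF, 0 to 25 °C
Reagents that add atoms: none
Why: Fluoride-driven desilylation through the strong Si–F bond, buffered with acetic acid so that the coumarin lactone never meets a basic alkoxide.

Step 9
Reactants: 17 rac-8-(1-hydroxy-3-methylbutyl)-7-methoxy-2H-chromen-2-one
Product: 18 7-methoxy-8-(3-methylbutanoyl)-2H-chromen-2-one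
Conditions: Dess–Martin periodinane, CH2Cl2, 0 to 25 °C
Reagents that add atoms: none
Why: Dess–Martin oxidation turns the secondary benzylic alcohol into the aryl ketone under near-neutral conditions that leave the coumarin alone, and it removes the only stereocentre of the route.

Step 10
Reactants: 18 7-methoxy-8-(3-methylbutanoyl)-2H-chromen-2-one
Product: 19 1-(7-methoxy-2-oxo-2H-chromen-8-yl)-3-methylbutane-1,2-dione
Conditions: SeO2 (1.5 equiv), wet 1,4-dioxane, 100 °C
Reagents that add atoms: selenium dioxide, O=[Se]=O
Why: Riley oxidation, in which SeO2 attacks the enol of the aryl ketone at its only α-methylene group (the aryl side has no α-hydrogen) and converts CH2 into C=O, the usual outcome for aryl alkyl ketones.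

Step 11
Reactants: 19 1-(7-methoxy-2-oxo-2H-chromen-8-yl)-3-methylbutane-1,2-dione; 20 3-methylbutanoyl chloride (isovaleryl chloride)
Product: 22 exotimarin H, via potassium enolate 21 (not isolated)
Conditions: KN(SiMe3)2 (1.05 equiv), THF, −78 °C; then 20, −78 to 0 °C
Reagents that add atoms: none
Why: Enolate O-acylation, in which deprotonation at the only enolisable position (the isopropyl methine) gives the tetrasubstituted enolate 21 and the hard acyl chloride reacts at oxygen because C-acylation would have to build a quaternary carbon, the new alkene carrying two identical methyl groups so that no geometric isomers can arise.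

**Compound list**

1 | methyl 4-oxobutanoate | COC(=O)CCC=O | starting material
2 | methyl (E)-6-oxohept-4-enoate | COC(=O)CC/C=C/C(C)=O | intermediate
3 | methyl (E)-9,9,9-trifluoro-6,8-dioxonon-4-enoate | COC(=O)CC/C=C/C(=O)CC(=O)C(F)(F)F | intermediate
4 | methyl (E)-7-diazo-6-oxohept-4-enoate | COC(=O)CC/C=C/C(=O)C=[N+]=[N-] | intermediate
5 | 2-chloro-1,1-dimethoxyethane | COC(CCl)OC | starting material
6 | 3-methylbutanal | CC(C)CC=O | starting material
7 | (methoxyethynyl)lithium | [Li]C#COC | intermediate
8 | rac-1-methoxy-5-methylhex-1-yn-3-ol | COC#CC(O)CC(C)C | intermediate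
9 | rac-tert-butyl[(1-methoxy-5-methylhex-1-yn-3-yl)oxy]dimethylsilane | COC#CC(CC(C)C)O[Si](C)(C)C(C)(C)C | intermediate
10 | methyl (E)-7-oxohepta-4,6-dienoate (vinylketene) | COC(=O)CC/C=C/C=C=O | intermediate
11 | methyl (E)-5-{3-[1-(tert-butyldimethylsilyloxy)-3-methylbutyl]-2-methoxy-4-oxocyclobut-2-en-1-yl}pent-4-enoate (racemic, diastereomer mixture) | COC(=O)CC/C=C/C1C(OC)=C(C(CC(C)C)O[Si](C)(C)C(C)(C)C)C1=O | intermediate
12 | rac-methyl (4E,6E)-8-[1-(tert-butyldimethylsilyloxy)-3-methylbutyl]-7-methoxy-9-oxonona-4,6,8-trienoate (dienylketene, C5 and C8 cis on the C6=C7 bond) | COC(=O)CC/C=C/C=C(/OC)C(=C=O)C(CC(C)C)O[Si](C)(C)C(C)(C)C | intermediate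
13 | methyl 3-{3-[1-(tert-butyldimethylsilyloxy)-3-methylbutyl]-4-methoxy-2-oxocyclohexa-3,5-dien-1-yl}propanoate (racemic, diastereomer mixture) | COC(=O)CCC1C=CC(OC)=C(C(CC(C)C)O[Si](C)(C)C(C)(C)C)C1=O | intermediate
14 | rac-methyl 3-{3-[1-(tert-butyldimethylsilyloxy)-3-methylbutyl]-2-hydroxy-4-methoxyphenyl}propanoate | COC(=O)CCc1ccc(OC)c(C(CC(C)C)O[Si](C)(C)C(C)(C)C)c1O | intermediate
15 | rac-8-[1-(tert-butyldimethylsilyloxy)-3-methylbutyl]-7-methoxy-3,4-dihydro-2H-chromen-2-one | COc1ccc2CCC(=O)Oc2c1C(CC(C)C)O[Si](C)(C)C(C)(C)C | intermediate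
16 | rac-8-[1-(tert-butyldimethylsilyloxy)-3-methylbutyl]-7-methoxy-2H-chromen-2-one | COc1ccc2ccc(=O)oc2c1C(CC(C)C)O[Si](C)(C)C(C)(C)C | intermediate
17 | rac-8-(1-hydroxy-3-methylbutyl)-7-methoxy-2H-chromen-2-one | COc1ccc2ccc(=O)oc2c1C(O)CC(C)C | intermediate
18 | 7-methoxy-8-(3-methylbutanoyl)-2H-chromen-2-one | COc1ccc2ccc(=O)oc2c1C(=O)CC(C)C | intermediate
19 | 1-(7-methoxy-2-oxo-2H-chromen-8-yl)-3-methylbutane-1,2-dione | COc1ccc2ccc(=O)oc2c1C(=O)C(=O)C(C)C | intermediate
20 | 3-methylbutanoyl chloride | CC(C)CC(Cl)=O | starting material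
21 | potassium 1-(7-methoxy-2-oxo-2H-chromen-8-yl)-3-methyl-1-oxobut-2-en-2-olate | CC(C)=C([O-])C(=O)c1c(OC)ccc2ccc(=O)oc12.[K+] | intermediate
22 | exotimarin H, 1-(7-methoxy-2-oxo-2H-chromen-8-yl)-3-methyl-1-oxobut-2-en-2-yl 3-methylbutanoate | COc1ccc2ccc(=O)oc2c1C(=O)C(OC(=O)CC(C)C)=C(C)C | target

**Count**

Total step count: 11.
Longest linear sequence: 9 steps (steps 1, 2 and 5 to 11, from methyl 4-oxobutanoate); the ynol ether arm (steps 3 and 4) joins at step 5.

**Steps most likely to fail**

1. Step 5. The vinylketene may be lost to dimerisation or to acylation of the product phenol before the α-branched, sterically shielded ynol ether intercepts it, and the ynol ether may degrade under irradiation. The fallback sets out from 3-methylbutanoyl chloride 20 and comes back at ketone 18; ring A is then bought instead of built. Commercial 7-hydroxycoumarin (Oc1ccc2ccc(=O)oc2c1) would be O-acylated with 20 (pyridine, CH2Cl2) to 2-oxo-2H-chromen-7-yl 3-methylbutanoate F1. Fries rearrangement (AlCl3, 150 °C) should move the acyl group to C8, the position between the two oxygens that this rearrangement of 7-acyloxycoumarins favours, giving 7-hydroxy-8-(3-methylbutanoyl)-2H-chromen-2-one F2. O-Methylation (MeI, K2CO3, acetone, reflux) would then give 18, and steps 10 and 11 follow unchanged.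

2. Step 10. Enolisation of the twisted, doubly ortho-substituted aryl ketone may be slow, and further oxidation at the isopropyl methine of the product may compete. The fallback sets out from 18 and comes back at 19. Soft enolisation (Me3SiOTf, Et3N, CH2Cl2, 0 °C) should give 7-methoxy-8-[(Z)-3-methyl-1-(trimethylsilyloxy)but-1-en-1-yl]-2H-chromen-2-one F3; either alkene geometry would serve. Rubottom oxidation with mCPBA (CH2Cl2, 0 °C) should give rac-7-methoxy-8-[3-methyl-2-(trimethylsilyloxy)butanoyl]-2H-chromen-2-one F4. Aqueous citric acid in THF would free rac-8-(2-hydroxy-3-methylbutanoyl)-7-methoxy-2H-chromen-2-one F5, and Dess–Martin oxidation (CH2Cl2, 25 °C) would give 19.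

3. Step 7. Hydride abstraction at the silyloxy-bearing benzylic carbon may compete with abstraction at C4, or the dehydrogenation may stall. The fallback sets out from 15 and comes back at 16. Enolisation of the lactone with LiN(iPr)2 (THF, −78 °C) and trapping with PhSeBr should give 8-[1-(tert-butyldimethylsilyloxy)-3-methylbutyl]-7-methoxy-3-(phenylselanyl)-3,4-dihydro-2H-chromen-2-one F6 as a diastereomer mixture. Oxidation with H2O2 (pyridine, CH2Cl2, 0 °C) would give the selenoxide 8-[1-(tert-butyldimethylsilyloxy)-3-methylbutyl]-7-methoxy-3-(phenylseleninyl)-3,4-dihydro-2H-chromen-2-one F7, whose syn-elimination toward C4 at 0 to 25 °C gives 16.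

**Further compounds**

F1 | step 5 | 2-oxo-2H-chromen-7-yl 3-methylbutanoate | CC(C)CC(=O)Oc1ccc2ccc(=O)oc2c1
F2 | step 5 | 7-hydroxy-8-(3-methylbutanoyl)-2H-chromen-2-one | CC(C)CC(=O)c1c(O)ccc2ccc(=O)oc12
F3 | step 10 | 7-methoxy-8-[(Z)-3-methyl-1-(trimethylsilyloxy)but-1-en-1-yl]-2H-chromen-2-one | COc1ccc2ccc(=O)oc2c1/C(O[Si](C)(C)C)=C/C(C)C
F4 | step 10 | rac-7-methoxy-8-[3-methyl-2-(trimethylsilyloxy)butanoyl]-2H-chromen-2-one | COc1ccc2ccc(=O)oc2c1C(=O)C(O[Si](C)(C)C)C(C)C
F5 | step 10 | rac-8-(2-hydroxy-3-methylbutanoyl)-7-methoxy-2H-chromen-2-one | COc1ccc2ccc(=O)oc2c1C(=O)C(O)C(C)C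
F6 | step 7 | 8-[1-(tert-butyldimethylsilyloxy)-3-methylbutyl]-7-methoxy-3-(phenylselanyl)-3,4-dihydro-2H-chromen-2-one (racemic, diastereomer mixture) | COc1ccc2CC([Se]c3ccccc3)C(=O)Oc2c1C(CC(C)C)O[Si](C)(C)C(C)(C)C
F7 | step 7 | 8-[1-(tert-butyldimethylsilyloxy)-3-methylbutyl]-7-methoxy-3-(phenylseleninyl)-3,4-dihydro-2H-chromen-2-one (racemic, diastereomer mixture) | COc1ccc2CC([Se](=O)c3ccccc3)C(=O)Oc2c1C(CC(C)C)O[Si](C)(C)C(C)(C)C
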